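## The problem

CNP0138989.1 is a briarane diterpenoid. With briarane numbering, a cyclohexene (ring A: C1, C10–C14) is trans-fused through the quaternary C1 and C10 to a ten-membered carbocycle (ring B: C1–C10). Ring B carries a γ-lactone (ring C: O, C7, C8, C17, C19) fused across C7–C8. Nine stereocenters must be set (C1, C2, C7, C8, C9, C10, C13, C14, C17), seven of them contiguous along C13–C14–C1–C10–C9–C8–C7. C1 is the natural pivot: it can steer C13 and C14 inside ring A and, through a stereospecific relay, C10 and C9. C7 is too remote for this and is better taken from the chiral pool, C8 and C17 can be set together by a tethered addition from the C7 oxygen, and C2 by reagent control. Ring B is the main obstacle: a ten-membered ring with a Z trisubstituted alkene (C5=C6), a neopentyl carbinol (C2) and a fully oxygenated C7–C8–C9 strip is a poor candidate for end-to-end closure. The target is also fragile: a C2 propionate sits 1,3 to the C14 butyrate (acyl migration), the C13 butyrate and the C7 lactone oxygen are allylic, and the tertiary β-hydroxy lactone at C8 can undergo retro-aldol cleavage or dehydration, so acylations and lactone formation belong at the end. The feature that opens ring B is the array C2(–O)/C3–C4/C5=C6: with C2 at the ketone level it is a γ,δ-unsaturated carbonyl unit, the product pattern of a Claisen rearrangement, and C6, an alkene carbon in the target, can give up an oxygen without loss.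

## Retrosynthesis

Ring C and the esters come off first. Target 46 is the C9 p-methoxybenzyl (PMB) ether 45 after oxidative deprotection. In 45 the C8–C17 bond is cut, giving the C7 2-bromopropionate C8 ketone 44. This cut is preferred to an intermolecular propionate addition because the C7 oxygen then delivers C17 to C8 and both new centers arise in one tethered step. 44 comes from the C7,C8 diol 41 by acylation at O7 and oxidation at C8, and 41 from acetonide 40. The butyrates of 40 and the propionate of 37 are then removed in turn, and the C2 carbinol 35 goes back to ketone 34. Ketone 34 is far simpler than 46: no ester, no lactone, four masked hydroxyls and a single carbonyl group. The forward steps must distinguish O7 from O8 and set C2 by reagent control.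

Ring B is opened next. In 34 the C3–C4 bond is cut and C6 is rejoined to the C2 oxygen, which gives the 2-methylene oxocane 33 with an isopropenyl group on C6. Against direct closures at C8–C9 or C2–C3, this cut turns the ten-membered ring problem into a [3,3] shift inside a preformed eight-membered ring, and the tether fixes the Z alkene. 33 is the methylenation product of lactone 31. The forward reaction must be run so that no methylenating agent is present when the ketone appears, and the enol ether must survive until it rearranges.

The eight-membered ring is then cut at the C2(=O)–O6 bond, leading to hydroxy acid 30. A C–O closure is chosen over a C–C closure because the trans ring A junction and the trans dioxolane on C7–C8 already bend the chain. The price is a lactonisation at a neopentyl carboxyl, which asks for a strong acyl activator and high dilution.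

Hydroxy acid 30 is cut at C9–C10. Through 29–26 it goes back to homoallylic alcohol 25, which divides into the ring A allylboronate 24 and the C6–C9 aldehyde 8. This is the most convergent cut. Allylboration forms C9–C10, sets C9 and C10 together through a closed transition state, and leaves the alkene at C11–C12. An aldol reaction from a C11 ketone would give the anti C9/C10 relationship instead of the syn one needed, and a cut at C8–C9 would need an oxygenated C8 nucleophile. The forward reaction needs a boronate of defined configuration at C12.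

Ring A boronate 24 is traced through carbonate 23, allylic alcohol 22, enone 21, pivalate 20, alcohol 19, bis-silyl ether 18, diol 17 and hydroxy ketone 16 to the cyclohexadiene amide 14. In 14 the C1–CH3 bond is cut, which leads to benzamide 11, made from 2-methoxy-5-methylbenzoic acid 9 and the auxiliary (S)-2-(methoxymethyl)pyrrolidine 10, with iodomethane 12. The aromatic ring already holds the C14 oxygen and the C11 methyl group in the right places, and the Birch alkylation sets C1 as a single enantiomer. The amide then shields one face for the oxidation at C13.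

Aldehyde 8 is cut at C5–C6. Through alcohol 7 and silyl ether 6 it goes back to allylic alcohol 5, made from aldehyde 3 and isopropenylmagnesium bromide 4. Aldehyde 3 comes via mono-ether 2 from the C2-symmetric diol 1, which carries C7 and C8 of L-tartaric acid. C7 is thus bought with the right configuration. C8 is a stereocenter only until it is oxidised, and C6 only until the key step.

## Roads not taken

Alternative 1: Ring A by a Diels–Alder reaction with the alkene at C12–C13. The cut is at C1–C14 and C10–C11. Forward, the silyloxy diene A2 adds endo to the 2-methyl enal A3 under a chiral oxazaborolidinium catalyst and gives aldehyde A1, with C1, C10, C11 and C14 set and the C2 and C9 carbons in place. For ring A alone this is the better road: it is catalytic in chirality, needs no auxiliary and is several steps shorter than steps 7–17. Its weak points for this target are three. The β-substituted 2-methyl enal is a sluggish dienophile. The alkene lies at C12–C13, so an oxidative transposition is needed to reach C11=C12 with the C13 oxygen trans to C14. And C9 sits on ring A as a carbinol carbon, which forces the oxygenated chain to be attached as a C8 nucleophile or built linearly. Against the shorter ring A, the chosen plan sets the one-step union of ring A with the whole C4–C9 chain and a C11 methyl and C14 oxygen that come from the arene. Alternative 1 also offers nothing for ring B.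

Alternative 2: Samarium Reformatsky closure of ring C as the organising step. The cut is C8–C17. Forward, SmI2 turns the C7 2-bromopropionate of ketone A5 into a samarium enolate that adds to C8 and gives A4, the C9 triethylsilyl ether of the target. Its merits are real: two stereocenters and a ring in one mild step, at the very end, with all esters in place. The chosen plan uses this reaction as its step 34. As a strategy it is incomplete, because A5 already contains ring B, the Z alkene and seven stereocenters. Its own risks are reductive loss of the α-acyloxy group and the face selectivity at C8. In stereocenters formed it is superior to the Claisen step, which forms none. The chosen plan has ring B to set against that.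

Alternative 3: Nozaki–Hiyama–Kishi closure of ring B at C8–C9. Forward, CrCl2 with catalytic NiCl2 converts the C8 iodide of the seco aldehyde A7 into a vinylchromium species that adds to the C9 aldehyde and gives A6, with rings A, B and C and a butenolide alkene at C8–C17. In functional-group tolerance and protecting-group economy this is the better road: all three esters can be present, and the ring is closed last by a reaction with a good record for medium rings. The weak points lie around the key step. The ten-membered ring is closed end to end. The C9 configuration is left to the ring conformation. The Z C5=C6 alkene and the neopentyl C1–C2 bond must be made in an open chain. The butenolide must afterwards be hydrated across a tetrasubstituted alkene to give the C8 hydroxyl and C17 hydrogen with the right faces. The chosen plan keeps the C8 oxygen from the start, obtains the Z alkene from the tether, and makes ring B by a pericyclic ring expansion instead of a dilution-dependent cyclisation. It pays for this with more protecting-group steps.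

Key step: step 26

Remark: briarane numbering is used for all intermediates; C2 is the carbon that ends as the propionate carbinol.

Assumption: the (S)-auxiliary 10 is taken to give the (R) configuration at C1 of 14 (methylation of the chelated potassium enolate on the face away from the methoxymethyl arm); if the sense is the opposite, the (R)-auxiliary is used and nothing else changes.

## Route

Step 1
Reactants: 1 (4S,5S)-2,2-dimethyl-1,3-dioxolane-4,5-dimethanol
Product: 2 mono(4-methoxybenzyl) ether of 1 (C9 oxygen protected, C6 hydroxyl free)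
Conditions: NaH (1.0 equiv), 4-methoxybenzyl chloride, Bu4NI (cat.), THF/DMF, 0 °C to rt
Reagents that add atoms: 4-methoxybenzyl chloride, COc1ccc(CCl)cc1
Why: Williamson etherification of a C2-symmetric diol, so either hydroxyl gives the same mono-ether; one equivalent of base keeps bis-alkylation low and recovered diol is recycled.

Step 2
Reactants: 2 mono-PMB ether
Product: 3 (4R,5S)-5-[(4-methoxybenzyloxy)methyl]-2,2-dimethyl-1,3-dioxolane-4-carbaldehyde (C6 aldehyde)
Conditions: Dess–Martin periodinane, NaHCO3, CH2Cl2, 0 °C to rt
Reagents that add atoms: none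
Why: Dess–Martin oxidation is neutral and should not epimerise the α-alkoxy aldehyde.

Step 3
Reactants: 3 C6 aldehyde; 4 isopropenylmagnesium bromide
Product: 5 (S)-1-[(4S,5S)-5-[(4-methoxybenzyloxy)methyl]-2,2-dimethyl-1,3-dioxolan-4-yl]-2-methylprop-2-en-1-ol (6,7-anti allylic alcohol)
Conditions: THF, −78 °C; then H2O/NH4Cl
Reagents that add atoms: isopropenylmagnesium bromide 4, CC(=C)[Mg]Br
Why: Grignard addition under Felkin–Anh control: attack anti to the α-C–O bond of the dioxolane should favour the 6,7-anti carbinol, and the syn epimer is removed by chromatography. C6 is lost in step 26, so its configuration is chosen for accessibility only.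

Step 4
Reactants: 5 allylic alcohol
Product: 6 C6 triethylsilyl ether of 5
Conditions: Et3SiCl, imidazole, DMF, 0 °C
Reagents that add atoms: chlorotriethylsilane, CC[Si](Cl)(CC)CC
Why: Standard silylation; the triethylsilyl group is later removed in the presence of two hindered tert-butyldimethylsilyl ethers.

Step 5
Reactants: 6 triethylsilyl ether
Product: 7 C9 primary alcohol (C7,C8 acetonide, C6 triethylsilyl ether, isopropenyl group)
Conditions: 2,3-dichloro-5,6-dicyano-1,4-benzoquinone (DDQ), CH2Cl2/pH 7 buffer, 0 °C
Reagents that add atoms: none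
Why: Oxidative cleavage of the PMB ether via its benzylic oxocarbenium ion; silyl ether, acetonide and alkene are inert under buffered conditions.

Step 6
Reactants: 7 primary alcohol
Product: 8 C6–C9 aldehyde (C9 formyl, C7,C8 acetonide, C6 triethylsilyl ether, isopropenyl group)
Conditions: Dess–Martin periodinane, NaHCO3, CH2Cl2, 0 °C to rt
Reagents that add atoms: none
Why: Dess–Martin oxidation; the aldehyde is used at once in step 18 to avoid epimerisation at C8.

Step 7
Reactants: 9 2-methoxy-5-methylbenzoic acid; 10 (S)-2-(methoxymethyl)pyrrolidine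
Product: 11 N-(2-methoxy-5-methylbenzoyl)-(S)-2-(methoxymethyl)pyrrolidine
Conditions: 1-ethyl-3-(3-dimethylaminopropyl)carbodiimide hydrochloride, 1-hydroxybenzotriazole (cat.), i-Pr2NEt, CH2Cl2, rt
Reagents that add atoms: none
Why: Carbodiimide amide coupling of an unhindered secondary amine.

Step 8
Reactants: 11 benzamide; 12 iodomethane
Product: 14 (R)-2-methoxy-1,5-dimethylcyclohexa-2,5-diene-1-carboxamide of auxiliary 10, via potassium amide enolate 13 (not isolated)
Conditions: K, NH3(l)/THF, t-BuOH (1 equiv), −78 °C; then MeI, −78 °C
Reagents that add atoms: iodomethane 12, CI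
Why: Birch reduction–alkylation of a chiral 2-methoxybenzamide: reduction at C1 and C12 gives a chelated potassium amide enolate that is methylated at C1 on the face away from the methoxymethyl arm, which sets the quaternary center. The 1,4-diene carries the C14 enol ether and the C11 methyl group from the arene.

Step 9
Reactants: 14 diene amide
Product: 16 α-hydroxy ketone (C13 hydroxyl trans to the carboxamide; C14 ketone), via methoxy epoxide 15 (not isolated)
Conditions: dimethyldioxirane (1.05 equiv), acetone/CH2Cl2, −78 to −20 °C; then H2O, NaHCO3, rt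
Reagents that add atoms: dimethyldioxirane, CC1(C)OO1; water, O
Why: Rubottom-type oxidation: the enol ether is far more nucleophilic than the trisubstituted C10=C11 alkene and is epoxidised on the face anti to the bulky carboxamide on C1, which sets C13. Hydrolysis of the methoxy epoxide gives the hydroxy ketone.

Step 10
Reactants: 16 α-hydroxy ketone
Product: 17 trans-C13,C14 diol (C14 hydroxyl cis to the carboxamide)
Conditions: Me4NBH(OAc)3, MeCN/AcOH, −30 °C
Reagents that add atoms: none
Why: Hydroxyl-directed (Evans–Saksena) reduction: hydride is delivered from the boron bound to the C13 oxygen, on the C13–O face, which sets C14 trans to C13. The same face is the one remote from the carboxamide.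

Step 11
Reactants: 17 diol
Product: 18 C13,C14 bis(tert-butyldimethylsilyl) ether
Conditions: t-BuMe2SiOTf, 2,6-lutidine, CH2Cl2, 0 °C to rt
Reagents that add atoms: tert-butyldimethylsilyl triflate, CC(C)(C)[Si](C)(C)OS(=O)(=O)C(F)(F)F
Why: The silyl triflate reaches the neopentyl C14 hydroxyl; protection precedes amide reduction so that no β-alkoxide can trigger retro-aldol opening of ring A.

Step 12
Reactants: 18 bis-silyl ether amide
Product: 19 C2 primary alcohol (C1 methyl and hydroxymethyl, C10=C11 alkene)
Conditions: LiNH2BH3 (from BH3·NH3 and LiN(i-Pr)2), THF, 0 to 23 °C; then H2O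
Reagents that add atoms: none
Why: Lithium amidotrihydroborate reduces hindered α-quaternary tertiary amides to primary alcohols with C–N cleavage; auxiliary 10 is released and recovered.

Step 13
Reactants: 19 primary alcohol
Product: 20 C2 pivalate
Conditions: pivaloyl chloride, pyridine, 4-dimethylaminopyridine (cat.), CH2Cl2, rt
Reagents that add atoms: pivaloyl chloride, CC(C)(C)C(Cl)=O
Why: Acylation of the primary alcohol; the pivalate survives the oxidation, borylation and alkylation steps and is removed reductively in step 20.

Step 14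
Reactants: 20 pivalate
Product: 21 C12 enone (C12 ketone conjugated with C10=C11)
Conditions: Rh2(cap)4 (dirhodium tetrakis(caprolactamate), 1 mol %), t-BuOOH, K2CO3, CH2Cl2, rt
Reagents that add atoms: tert-butyl hydroperoxide, CC(C)(C)OO
Why: Dirhodium-catalysed allylic oxidation with tert-butyl hydroperoxide: C12 is the only allylic methylene (C1 is quaternary), and methylene oxidation to the enone is faster than oxidation of the C11 methyl group.

Step 15
Reactants: 21 enone
Product: 22 C12 allylic alcohol (hydroxyl trans to the C13 silyl ether)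
Conditions: NaBH4, CeCl3·7H2O, MeOH, −78 °C
Reagents that add atoms: none
Why: Luche 1,2-reduction. The half-chair with both silyloxy groups pseudo-equatorial is favoured, because the diaxial form suffers a syn-pentane clash between the C13 silyloxy group and the C1 methyl group; axial hydride delivery to it places the C12 hydroxyl trans to the C13 oxygen.

Step 16
Reactants: 22 allylic alcohol
Product: 23 C12 methyl carbonate
Conditions: ClCO2Me, pyridine, 4-dimethylaminopyridine (cat.), CH2Cl2, 0 °C
Reagents that add atoms: methyl chloroformate, COC(Cl)=O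
Why: Carbonate formation with retention at C12; the carbonate ionises readily with zerovalent palladium and releases methoxide to activate the diboron reagent.

Step 17
Reactants: 23 allylic carbonate
Product: 24 C12 pinacol allylboronate (boron cis to the C13 silyl ether, C10=C11 alkene)
Conditions: Pd2(dba)3 (tris(dibenzylideneacetone)dipalladium, 2.5 mol %), bis(pinacolato)diboron, DMSO, 50 °C
Reagents that add atoms: bis(pinacolato)diboron, CC1(C)OB(OC1(C)C)B2OC(C)(C)C(C)(C)O2
Why: Miyaura-type allylic borylation: zerovalent palladium ionises the carbonate with inversion, and boron is transferred from palladium with retention to C12, the allyl terminus remote from the quaternary C1. The net inversion places boron on the face of the C13 oxygen.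

Step 18
Reactants: 24 allylboronate; 8 C6–C9 aldehyde
Product: 25 homoallylic alcohol (C9–C10 bond, C9 hydroxyl, C11=C12 alkene)
Conditions: toluene, 23 to 50 °C; then aq. NaHCO3
Reagents that add atoms: none
Why: Allylboration through a closed six-membered chair transition state: C9 bonds to C10 on the face that carried boron (cis to the C1 methyl group), and the ring-locked Z-type allyl unit gives the syn C9/C10 relationship, so both centers are set by the reagent. The aldehyde's own Felkin–Anh preference (8,9-anti) points the same way, a matched pair.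

Step 19
Reactants: 25 homoallylic alcohol
Product: 26 C9 PMB ether
Conditions: NaH, 4-methoxybenzyl bromide, Bu4NI (cat.), THF/DMF, 0 °C to rt
Reagents that add atoms: 4-methoxybenzyl bromide, COc1ccc(CBr)cc1
Why: Williamson etherification; the PMB ether survives the acid of step 31 and is removed oxidatively in the last step.

Step 20
Reactants: 26 PMB ether
Product: 27 C2 primary alcohol
Conditions: i-Bu2AlH, CH2Cl2, −78 °C; Rochelle salt
Reagents that add atoms: none
Why: Reductive removal of the pivalate, the only carbonyl group present.

Step 21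
Reactants: 27 primary alcohol
Product: 28 C2 aldehyde
Conditions: Dess–Martin periodinane, NaHCO3, CH2Cl2, rt
Reagents that add atoms: none
Why: Dess–Martin oxidation of a neopentyl alcohol to an aldehyde that cannot enolise.

Step 22
Reactants: 28 aldehyde
Product: 29 C2 carboxylic acid (C6 triethylsilyl ether)
Conditions: NaClO2, NaH2PO4, 2-methyl-2-butene, t-BuOH/H2O, 0 °C to rt
Reagents that add atoms: sodium chlorite, [Na+].[O-]Cl=O
Why: Pinnick oxidation; the alkene scavenger protects the isopropenyl and C11=C12 alkenes from hypochlorous acid.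

Step 23
Reactants: 29 acid
Product: 30 hydroxy acid (C6 hydroxyl free, C2 carboxyl)
Conditions: HF·pyridine, pyridine, THF, 0 °C
Reagents that add atoms: none
Why: Buffered fluoride removes the secondary triethylsilyl ether much faster than the two hindered tert-butyldimethylsilyl ethers.

Step 24
Reactants: 30 hydroxy acid
Product: 31 eight-membered lactone (C2 carbonyl bound to the C6 oxygen)
Conditions: 2-methyl-6-nitrobenzoic anhydride, 4-dimethylaminopyridine, Et3N, CH2Cl2 (1 mM, syringe pump), rt
Reagents that add atoms: none
Why: Shiina lactonisation: the mixed anhydride is attacked by the pyridine catalyst at the aliphatic carbonyl, since the 2,6-disubstituted aroyl carbonyl is more shielded, and slow addition favours ring closure. The trans ring A junction and the trans dioxolane pre-bend the chain.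

Step 25
Reactants: 31 lactone; 32 Cp2Ti(CH2)(Cl)AlMe2 (Tebbe reagent)
Product: 33 2-methylene oxocane (oxygen bridging C2 and C6, isopropenyl group on C6)
Conditions: Cp2Ti(CH2)(Cl)AlMe2 in toluene, pyridine (cat.), THF, −40 to 0 °C; aq. NaOH, basic alumina
Reagents that add atoms: Cp2Ti(CH2)(Cl)AlMe2 32, C[Al](C)C[Ti](Cl)(C1C=CC=C1)C1C=CC=C1
Why: Tebbe methylenation of the lactone carbonyl by [2+2] addition of the titanium methylidene and cycloreversion. The low temperature keeps the enol ether from rearranging while a methylenating agent is still present.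

Step 26
Reactants: 33 2-methylene oxocane
Product: 34 cyclodecenone (ring B with C2 ketone and Z C5=C6 alkene)
Conditions: o-xylene, Et3N (trace), base-washed glass, 140 °C, sealed tube
Reagents that add atoms: none
Why: Heating triggers a concerted [3,3]-sigmatropic shift of the allyl vinyl ether O–C2(=C3H2)/C6–C5(Me)=C4H2: C3 bonds to C4 while the ring C6–O bond breaks, C2 becomes a ketone and C5=C6 the ring alkene. The closest known reaction type is the Claisen ring expansion of 2-methylene oxacycles that carry an alkenyl group next to oxygen, established for six- and seven-membered ethers; the oxocane extends the ring size. Ring B is closed by ring expansion: the eight-membered ether becomes the ten-membered carbocycle as oxygen leaves the ring and C3, C4 and C5 enter it, so no end-to-end cyclisation is asked for. No stereocenter is formed, since C6 becomes trigonal and C3 and C4 are methylenes. The selectivity needed is the Z geometry of C5=C6: the torsion about O–C6 cannot become anti inside the oxocane, so the C6–C7 bond must be pseudo-axial in the chair-like array, which places C7 cis to C4. The quaternary C1 blocks isomerisation of the exocyclic enol ether into the ring, and base-washed glass with a trace of amine suppresses hydrolysis and ionisation of the allylic C6–O bond.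

Step 27
Reactants: 34 cyclodecenone
Product: 35 (2S)-C2 alcohol
Conditions: (R)-1-methyl-3,3-diphenyltetrahydro-1H,3H-pyrrolo[1,2-c][1,3,2]oxazaborole (CBS catalyst), catecholborane, toluene, −78 to −40 °C
Reagents that add atoms: none
Why: Corey–Bakshi–Shibata reduction: the catalyst distinguishes the quaternary C1 side (large) from the C3 methylene side (small), and the (R)-catalyst should give the (S)-carbinol. Catecholborane does not hydroborate the trisubstituted alkenes at this temperature.

Step 28
Reactants: 35 C2 alcohol; 36 propionic anhydride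
Product: 37 C2 propionate
Conditions: 4-dimethylaminopyridine, Et3N, CH2Cl2, rt
Reagents that add atoms: propionic anhydride 36, CCC(=O)OC(=O)CC
Why: Nucleophile-catalysed acylation of the neopentyl secondary alcohol, done while C13 and C14 are still silylated so that only one hydroxyl is free.

Step 29
Reactants: 37 propionate
Product: 38 C13,C14 diol
Conditions: HF·pyridine, THF, 0 °C to rt
Reagents that add atoms: none
Why: Fluoride desilylation under mildly acidic conditions, under which the C2 propionate does not migrate to O14 and the acetonide and PMB ether stay.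

Step 30
Reactants: 38 diol; 39 butyric anhydride
Product: 40 C13,C14 dibutyrate
Conditions: 4-dimethylaminopyridine, pyridine, CH2Cl2, rt to 40 °C
Reagents that add atoms: butyric anhydride 39, CCCC(=O)OC(=O)CCC
Why: Exhaustive acylation of the allylic C13 and neopentyl C14 hydroxyls; with excess anhydride, acylation should outpace 1,3-transfer of the C2 propionate.

Step 31
Reactants: 40 dibutyrate
Product: 41 C7,C8 diol
Conditions: AcOH/H2O/THF (3:1:1), 40 °C
Reagents that add atoms: none
Why: Acid hydrolysis of the strained trans-fused dioxolane; esters and the PMB ether are stable to aqueous acetic acid.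

Step 32
Reactants: 41 C7,C8 diol; 42 2-bromopropionyl bromide
Product: 43 C7 2-bromopropionate (C8 hydroxyl free, both configurations at the bromide carbon)
Conditions: pyridine, CH2Cl2, −78 °C
Reagents that add atoms: 2-bromopropionyl bromide 42, CC(Br)C(Br)=O
Why: Kinetic mono-acylation: the allylic C7 hydroxyl, next to a trigonal carbon, is more accessible than the C8 hydroxyl, which lies between two branched carbons and beside the C9 PMB ether. The configuration at the bromide carbon is lost at the enolate stage.

Step 33
Reactants: 43 bromopropionate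
Product: 44 C8 ketone
Conditions: Dess–Martin periodinane, NaHCO3, CH2Cl2, 0 °C
Reagents that add atoms: none
Why: Buffered Dess–Martin oxidation of the remaining secondary alcohol; neutral conditions avoid enolisation toward the doubly activated C7.

Step 34
Reactants: 44 bromo ester ketone
Product: 45 C9 PMB ether of the target (ring C closed, C8 tertiary alcohol)
Conditions: SmI2 (2.2 equiv), THF, −78 °C; pH 7 buffer
Reagents that add atoms: none
Why: Samarium Reformatsky reaction: SmI2 reduces the C–Br bond faster than any other group, and the trivalent samarium enolate adds to the C8 ketone through a chelated transition state, forming C8–C17. The short tether delivers C17 from the side of the C7 oxygen with the C6–C7–C8–C9 segment extended, which should give the trans-fused lactone with the C17 methyl cis to the C8 hydroxyl; C17 is α to the lactone carbonyl and can be equilibrated if needed.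

Step 35
Reactants: 45 PMB ether
Product: 46 CNP0138989.1
Conditions: 2,3-dichloro-5,6-dicyano-1,4-benzoquinone, CH2Cl2/pH 7 buffer, 0 °C
Reagents that add atoms: none
Why: Oxidative PMB removal under neutral conditions, which spare the three esters and the β-hydroxy lactone.

## Compound list

1 | (4S,5S)-2,2-dimethyl-1,3-dioxolane-4,5-dimethanol (2,3-O-isopropylidene-L-threitol) | OC[C@@H]1OC(C)(C)O[C@H]1CO | starting material
2 | [(4S,5S)-5-[(4-methoxybenzyloxy)methyl]-2,2-dimethyl-1,3-dioxolan-4-yl]methanol | COc1ccc(COC[C@@H]2OC(C)(C)O[C@H]2CO)cc1 | intermediate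
3 | (4R,5S)-5-[(4-methoxybenzyloxy)methyl]-2,2-dimethyl-1,3-dioxolane-4-carbaldehyde | COc1ccc(COC[C@@H]2OC(C)(C)O[C@H]2C=O)cc1 | intermediate
4 | isopropenylmagnesium bromide | CC(=C)[Mg]Br | starting material
5 | (S)-1-[(4S,5S)-5-[(4-methoxybenzyloxy)methyl]-2,2-dimethyl-1,3-dioxolan-4-yl]-2-methylprop-2-en-1-ol (6,7-anti) | COc1ccc(COC[C@@H]2OC(C)(C)O[C@H]2[C@@H](O)C(C)=C)cc1 | intermediate
6 | C6 triethylsilyl ether of 5 | COc1ccc(COC[C@@H]2OC(C)(C)O[C@H]2[C@@H](O[Si](CC)(CC)CC)C(C)=C)cc1 | intermediate
7 | C9 primary alcohol with C7,C8 acetonide, C6 triethylsilyl ether and isopropenyl group | OC[C@@H]1OC(C)(C)O[C@H]1[C@@H](O[Si](CC)(CC)CC)C(C)=C | intermediate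
8 | C6–C9 aldehyde (C9 formyl, C7,C8 acetonide, C6 triethylsilyl ether, isopropenyl group) | O=C[C@@H]1OC(C)(C)O[C@H]1[C@@H](O[Si](CC)(CC)CC)C(C)=C | intermediate
9 | 2-methoxy-5-methylbenzoic acid | COc1ccc(C)cc1C(=O)O | starting material
10 | (S)-2-(methoxymethyl)pyrrolidine | COC[C@@H]1CCCN1 | starting material
11 | N-(2-methoxy-5-methylbenzoyl)-(S)-2-(methoxymethyl)pyrrolidine | COc1ccc(C)cc1C(=O)N1CCC[C@H]1COC | intermediate
12 | iodomethane | CI | starting material
13 | potassium amide enolate of the Birch-reduced benzamide | COC1=CCC(C)=CC1=C(O[K])N1CCC[C@H]1COC | intermediate (not isolated)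
14 | (R)-2-methoxy-1,5-dimethylcyclohexa-2,5-diene-1-carboxamide of (S)-2-(methoxymethyl)pyrrolidine | COC1=CCC(C)=C[C@@]1(C)C(=O)N1CCC[C@H]1COC | intermediate
15 | C13,C14 methoxy epoxide of 14 (epoxide oxygen trans to the carboxamide) | CO[C@@]12O[C@@H]1CC(C)=C[C@@]2(C)C(=O)N1CCC[C@H]1COC | intermediate (not isolated)
16 | ring A α-hydroxy ketone: C13 hydroxyl trans to the carboxamide, C14 ketone, C10=C11 alkene | O[C@@H]1CC(C)=C[C@@](C)(C(=O)N2CCC[C@H]2COC)C1=O | intermediate
17 | ring A trans-C13,C14 diol amide (C14 hydroxyl cis to the carboxamide) | O[C@@H]1CC(C)=C[C@@](C)(C(=O)N2CCC[C@H]2COC)[C@H]1O | intermediate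
18 | C13,C14 bis(tert-butyldimethylsilyl) ether of 17 | CC(C)(C)[Si](C)(C)O[C@@H]1CC(C)=C[C@@](C)(C(=O)N2CCC[C@H]2COC)[C@H]1O[Si](C)(C)C(C)(C)C | intermediate
19 | ring A C2 primary alcohol (C1 methyl and hydroxymethyl, trans C13,C14 silyl ethers, C10=C11 alkene) | CC(C)(C)[Si](C)(C)O[C@@H]1CC(C)=C[C@@](C)(CO)[C@H]1O[Si](C)(C)C(C)(C)C | intermediate
20 | C2 pivalate of 19 | CC(C)(C)[Si](C)(C)O[C@@H]1CC(C)=C[C@@](C)(COC(=O)C(C)(C)C)[C@H]1O[Si](C)(C)C(C)(C)C | intermediate
21 | ring A C12 enone | CC(C)(C)[Si](C)(C)O[C@@H]1C(=O)C(C)=C[C@@](C)(COC(=O)C(C)(C)C)[C@H]1O[Si](C)(C)C(C)(C)C | intermediate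
22 | ring A C12 allylic alcohol (hydroxyl trans to the C13 silyl ether) | CC(C)(C)[Si](C)(C)O[C@@H]1[C@@H](O)C(C)=C[C@@](C)(COC(=O)C(C)(C)C)[C@H]1O[Si](C)(C)C(C)(C)C | intermediate
23 | C12 methyl carbonate of 22 | CC(C)(C)[Si](C)(C)O[C@@H]1[C@@H](OC(=O)OC)C(C)=C[C@@](C)(COC(=O)C(C)(C)C)[C@H]1O[Si](C)(C)C(C)(C)C | intermediate
24 | ring A C12 pinacol allylboronate (boron cis to the C13 silyl ether) | CC(C)(C)[Si](C)(C)O[C@@H]1[C@H](B2OC(C)(C)C(C)(C)O2)C(C)=C[C@@](C)(COC(=O)C(C)(C)C)[C@H]1O[Si](C)(C)C(C)(C)C | intermediate
25 | homoallylic alcohol: ring A (C11=C12) joined at C10 to the C9 carbinol of the C6–C9 chain; C2 pivalate, C6 triethylsilyl ether | CC(C)(C)[Si](C)(C)O[C@@H]1C=C(C)[C@H]([C@H](O)[C@@H]2OC(C)(C)O[C@H]2[C@@H](O[Si](CC)(CC)CC)C(C)=C)[C@@](C)(COC(=O)C(C)(C)C)[C@H]1O[Si](C)(C)C(C)(C)C | intermediate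
26 | C9 PMB ether of 25 | CC(C)(C)[Si](C)(C)O[C@@H]1C=C(C)[C@H]([C@H](OCc3ccc(OC)cc3)[C@@H]2OC(C)(C)O[C@H]2[C@@H](O[Si](CC)(CC)CC)C(C)=C)[C@@](C)(COC(=O)C(C)(C)C)[C@H]1O[Si](C)(C)C(C)(C)C | intermediate
27 | C2 primary alcohol | CC(C)(C)[Si](C)(C)O[C@@H]1C=C(C)[C@H]([C@H](OCc3ccc(OC)cc3)[C@@H]2OC(C)(C)O[C@H]2[C@@H](O[Si](CC)(CC)CC)C(C)=C)[C@@](C)(CO)[C@H]1O[Si](C)(C)C(C)(C)C | intermediate
28 | C2 aldehyde | CC(C)(C)[Si](C)(C)O[C@@H]1C=C(C)[C@H]([C@H](OCc3ccc(OC)cc3)[C@@H]2OC(C)(C)O[C@H]2[C@@H](O[Si](CC)(CC)CC)C(C)=C)[C@@](C)(C=O)[C@H]1O[Si](C)(C)C(C)(C)C | intermediate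
29 | C2 carboxylic acid with C6 triethylsilyl ether | CC(C)(C)[Si](C)(C)O[C@@H]1C=C(C)[C@H]([C@H](OCc3ccc(OC)cc3)[C@@H]2OC(C)(C)O[C@H]2[C@@H](O[Si](CC)(CC)CC)C(C)=C)[C@@](C)(C(=O)O)[C@H]1O[Si](C)(C)C(C)(C)C | intermediate
30 | hydroxy acid (C2 carboxyl, C6 hydroxyl) | CC(C)(C)[Si](C)(C)O[C@@H]1C=C(C)[C@H]([C@H](OCc3ccc(OC)cc3)[C@@H]2OC(C)(C)O[C@H]2[C@@H](O)C(C)=C)[C@@](C)(C(=O)O)[C@H]1O[Si](C)(C)C(C)(C)C | intermediate
31 | ring A-fused eight-membered lactone (C2 carbonyl, C6 isopropenyl, C7,C8 acetonide, C9 PMB ether) | CC(C)(C)[Si](C)(C)O[C@@H]1C=C(C)[C@@H]2[C@H](OCc3ccc(OC)cc3)[C@@H]4OC(C)(C)O[C@H]4[C@H](C(C)=C)OC(=O)[C@@]2(C)[C@H]1O[Si](C)(C)C(C)(C)C | intermediate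
32 | Cp2Ti(CH2)(Cl)AlMe2 (Tebbe reagent) | C[Al](C)C[Ti](Cl)(C1C=CC=C1)C1C=CC=C1 | starting material
33 | ring A-fused 2-methylene oxocane (C6 isopropenyl, C7,C8 acetonide, C9 PMB ether, C13,C14 silyl ethers) | CC(C)(C)[Si](C)(C)O[C@@H]1C=C(C)[C@@H]2[C@H](OCc3ccc(OC)cc3)[C@@H]4OC(C)(C)O[C@H]4[C@H](C(C)=C)OC(=C)[C@@]2(C)[C@H]1O[Si](C)(C)C(C)(C)C | intermediate
34 | rings A and B with C2 ketone and Z C5=C6 alkene (C7,C8 acetonide, C9 PMB ether, C13,C14 silyl ethers) | CC(C)(C)[Si](C)(C)O[C@@H]1C=C(C)[C@@H]2[C@H](OCc3ccc(OC)cc3)[C@@H]4OC(C)(C)O[C@H]4/C=C(/C)CCC(=O)[C@@]2(C)[C@H]1O[Si](C)(C)C(C)(C)C | intermediate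
35 | (2S)-C2 alcohol | CC(C)(C)[Si](C)(C)O[C@@H]1C=C(C)[C@@H]2[C@H](OCc3ccc(OC)cc3)[C@@H]4OC(C)(C)O[C@H]4/C=C(/C)CC[C@H](O)[C@@]2(C)[C@H]1O[Si](C)(C)C(C)(C)C | intermediate
36 | propionic anhydride | CCC(=O)OC(=O)CC | starting material
37 | C2 propionate | CC(C)(C)[Si](C)(C)O[C@@H]1C=C(C)[C@@H]2[C@H](OCc3ccc(OC)cc3)[C@@H]4OC(C)(C)O[C@H]4/C=C(/C)CC[C@H](OC(=O)CC)[C@@]2(C)[C@H]1O[Si](C)(C)C(C)(C)C | intermediate
38 | C13,C14 diol | O[C@@H]1C=C(C)[C@@H]2[C@H](OCc3ccc(OC)cc3)[C@@H]4OC(C)(C)O[C@H]4/C=C(/C)CC[C@H](OC(=O)CC)[C@@]2(C)[C@H]1O | intermediate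
39 | butyric anhydride | CCCC(=O)OC(=O)CCC | starting material
40 | C13,C14 dibutyrate | CCCC(=O)O[C@@H]1C=C(C)[C@@H]2[C@H](OCc3ccc(OC)cc3)[C@@H]4OC(C)(C)O[C@H]4/C=C(/C)CC[C@H](OC(=O)CC)[C@@]2(C)[C@H]1OC(=O)CCC | intermediate
41 | C7,C8 diol | CCCC(=O)O[C@@H]1C=C(C)[C@@H]2[C@H](OCc3ccc(OC)cc3)[C@H](O)[C@@H](O)/C=C(/C)CC[C@H](OC(=O)CC)[C@@]2(C)[C@H]1OC(=O)CCC | intermediate
42 | 2-bromopropionyl bromide | CC(Br)C(Br)=O | starting material
43 | C7 2-bromopropionate with free C8 hydroxyl | CCCC(=O)O[C@@H]1C=C(C)[C@@H]2[C@H](OCc3ccc(OC)cc3)[C@H](O)[C@@H](OC(=O)C(C)Br)/C=C(/C)CC[C@H](OC(=O)CC)[C@@]2(C)[C@H]1OC(=O)CCC | intermediate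
44 | C7 2-bromopropionate C8 ketone | CCCC(=O)O[C@@H]1C=C(C)[C@@H]2[C@H](OCc3ccc(OC)cc3)C(=O)[C@@H](OC(=O)C(C)Br)/C=C(/C)CC[C@H](OC(=O)CC)[C@@]2(C)[C@H]1OC(=O)CCC | intermediate
45 | C9 PMB ether of the target | CCCC(=O)O[C@@H]1C=C(C)[C@@H]2[C@H](OCc4ccc(OC)cc4)[C@@]3(O)[C@H](/C=C(/C)CC[C@H](OC(=O)CC)[C@@]2(C)[C@H]1OC(=O)CCC)OC(=O)[C@@H]3C | intermediate
46 | CNP0138989.1 | CCCC(=O)O[C@@H]1C=C(C)[C@@H]2[C@H](O)[C@@]3(O)[C@H](/C=C(/C)CC[C@H](OC(=O)CC)[C@@]2(C)[C@H]1OC(=O)CCC)OC(=O)[C@@H]3C | target

## Step count and least certain steps

Total: 35 steps. Longest linear sequence: 29 steps (steps 7–35, from acid 9); aldehyde 8 takes 6 steps (steps 1–6).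

Step 26 (key step). The rearrangement may stall, because the oxocane must fold into a compact bicyclic transition state in which C4 approaches C3 next to the quaternary C1. At the temperature then required, ionisation of the allylic C6–O bond or hydrolysis of the enol ether could overtake the sigmatropic shift. The fallback forms the same C3–C4 bond by ionic chemistry and sets out from lactone 31. Addition of LiCH2SO2Ph (THF, −78 °C) opens the lactone to the hydroxy β-keto sulfone F1. Its C6 hydroxyl is converted with ClCO2Me and pyridine into the allylic methyl carbonate F2. Pd(PPh3)4 in THF at high dilution then ionises the carbonate, and the stabilised C3 carbanion attacks the less hindered C4 terminus of the allyl unit (Tsuji–Trost cyclisation) to give the 3-phenylsulfonyl cyclodecenone F3. Reductive desulfonylation with SmI2 and MeOH returns to the route at 34. The alkene geometry would have to be checked; the Z isomer is the less strained one in a ten-membered ring.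

Step 17 (with step 18). The stereochemical relay may erode: the allylpalladium intermediate can lose its configuration by exchange with zerovalent palladium, boron may be delivered to C10 instead of C12, or β-hydride loss may give a diene. Any of these would spoil the face or the site of the C9–C10 bond formation. The fallback sets out from allylic alcohol 22. CBr4 and PPh3 give the allylic bromide F4, which is coupled with aldehyde 8 by CrCl2 in THF/DMF (Nozaki–Hiyama–Kishi allylation) to return at 25. The allylchromium species equilibrates, the closed transition state still gives the syn C9/C10 relationship, and the face is then chosen by the C14 silyl ether and the C2 pivaloyloxymethyl group. Loss of the C13 silyloxy group by β-elimination would have to be watched.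

Step 24. Ring closure may lose to intermolecular esterification. Activation takes place at a neopentyl carboxyl and the eight-membered ring forms slowly, so dimers and the 2-methyl-6-nitrobenzoate of the C6 hydroxyl are likely diversions. The fallback activates the alcohol instead of the acid and sets out from hydroxy acid 30. Mitsunobu lactonisation (PPh3, diisopropyl azodicarboxylate, toluene, high dilution) lets the unhindered carboxylate oxygen displace the activated C6 oxygen with inversion and gives the C6-epimeric lactone F5. Cp2Ti(CH2)(Cl)AlMe2 converts it into the C6-epimeric 2-methylene oxocane F6. Heating as in step 26 erases C6 and returns to the route at 34; only the sense of the chair-like array differs.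

Step 32. Discrimination between the two secondary hydroxyls may be poor, or the acyl group may move from O7 to O8 before the oxidation, which would lead to the regioisomeric lactone. The fallback separates the two events and sets out from diol 41. Et3SiCl and imidazole at −40 °C silylate the less hindered allylic hydroxyl to give the C7 triethylsilyl ether F7. Dess–Martin oxidation gives the C8 ketone F8, and HF·pyridine releases the α-hydroxy ketone F9. Acylation of F9 with 42 and pyridine returns to the route at 44. A silyl group is bulkier than the acyl bromide and does not migrate under these conditions.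

## Further compounds

F1 | step 26 | hydroxy β-keto sulfone from ring opening of 31 (C2 ketone with phenylsulfonylmethyl group, C6 hydroxyl) | CC(C)(C)[Si](C)(C)O[C@@H]1C=C(C)[C@H]([C@H](OCc3ccc(OC)cc3)[C@@H]2OC(C)(C)O[C@H]2[C@@H](O)C(C)=C)[C@@](C)(C(=O)CS(=O)(=O)c4ccccc4)[C@H]1O[Si](C)(C)C(C)(C)C
F2 | step 26 | C6 methyl carbonate of F1 | CC(C)(C)[Si](C)(C)O[C@@H]1C=C(C)[C@H]([C@H](OCc3ccc(OC)cc3)[C@@H]2OC(C)(C)O[C@H]2[C@@H](OC(=O)OC)C(C)=C)[C@@](C)(C(=O)CS(=O)(=O)c4ccccc4)[C@H]1O[Si](C)(C)C(C)(C)C
F3 | step 26 | 3-phenylsulfonyl derivative of cyclodecenone 34 | CC(C)(C)[Si](C)(C)O[C@@H]1C=C(C)[C@@H]2[C@H](OCc3ccc(OC)cc3)[C@@H]4OC(C)(C)O[C@H]4/C=C(/C)CC(S(=O)(=O)c5ccccc5)C(=O)[C@@]2(C)[C@H]1O[Si](C)(C)C(C)(C)C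
F4 | step 17 | ring A C12 allylic bromide (bromide cis to the C13 silyl ether) | CC(C)(C)[Si](C)(C)O[C@@H]1[C@H](Br)C(C)=C[C@@](C)(COC(=O)C(C)(C)C)[C@H]1O[Si](C)(C)C(C)(C)C
F5 | step 24 | C6 epimer of lactone 31 | CC(C)(C)[Si](C)(C)O[C@@H]1C=C(C)[C@@H]2[C@H](OCc3ccc(OC)cc3)[C@@H]4OC(C)(C)O[C@H]4[C@@H](C(C)=C)OC(=O)[C@@]2(C)[C@H]1O[Si](C)(C)C(C)(C)C
F6 | step 24 | C6 epimer of 2-methylene oxocane 33 | CC(C)(C)[Si](C)(C)O[C@@H]1C=C(C)[C@@H]2[C@H](OCc3ccc(OC)cc3)[C@@H]4OC(C)(C)O[C@H]4[C@@H](C(C)=C)OC(=C)[C@@]2(C)[C@H]1O[Si](C)(C)C(C)(C)C
F7 | step 32 | C7 triethylsilyl ether of diol 41 | CCCC(=O)O[C@@H]1C=C(C)[C@@H]2[C@H](OCc3ccc(OC)cc3)[C@H](O)[C@@H](O[Si](CC)(CC)CC)/C=C(/C)CC[C@H](OC(=O)CC)[C@@]2(C)[C@H]1OC(=O)CCC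
F8 | step 32 | C8 ketone with C7 triethylsilyl ether | CCCC(=O)O[C@@H]1C=C(C)[C@@H]2[C@H](OCc3ccc(OC)cc3)C(=O)[C@@H](O[Si](CC)(CC)CC)/C=C(/C)CC[C@H](OC(=O)CC)[C@@]2(C)[C@H]1OC(=O)CCC
F9 | step 32 | C8 ketone with free C7 hydroxyl | CCCC(=O)O[C@@H]1C=C(C)[C@@H]2[C@H](OCc3ccc(OC)cc3)C(=O)[C@@H](O)/C=C(/C)CC[C@H](OC(=O)CC)[C@@]2(C)[C@H]1OC(=O)CCC
A1 | alternative 1 | ring A aldehyde with C1 methyl and formyl group, C10 benzyloxymethyl group, C11 methyl, C14 silyl ether and C12–C13 alkene | O=C[C@]1(C)[C@@H](COCc2ccccc2)[C@H](C)C=C[C@@H]1O[Si](C)(C)C(C)(C)C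
A2 | alternative 1 | (1E,3E)-1-(tert-butyldimethylsilyloxy)penta-1,3-diene | C/C=C/C=C/O[Si](C)(C)C(C)(C)C
A3 | alternative 1 | (E)-4-(benzyloxy)-2-methylbut-2-enal | O=C/C(C)=C/COCc1ccccc1
A4 | alternative 2 | C9 triethylsilyl ether of the target | CCCC(=O)O[C@@H]1C=C(C)[C@@H]2[C@H](O[Si](CC)(CC)CC)[C@@]3(O)[C@H](/C=C(/C)CC[C@H](OC(=O)CC)[C@@]2(C)[C@H]1OC(=O)CCC)OC(=O)[C@@H]3C
A5 | alternative 2 | C7 2-bromopropionate C8 ketone with C9 triethylsilyl ether | CCCC(=O)O[C@@H]1C=C(C)[C@@H]2[C@H](O[Si](CC)(CC)CC)C(=O)[C@@H](OC(=O)C(C)Br)/C=C(/C)CC[C@H](OC(=O)CC)[C@@]2(C)[C@H]1OC(=O)CCC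
A6 | alternative 3 | rings A, B and C with C9 alcohol and C8–C17 butenolide alkene | CCCC(=O)O[C@@H]1C=C(C)[C@@H]2[C@H](O)C=3[C@H](/C=C(/C)CC[C@H](OC(=O)CC)[C@@]2(C)[C@H]1OC(=O)CCC)OC(=O)C=3C
A7 | alternative 3 | seco aldehyde: ring A with C9 formyl group on C10 and a C2–C7 chain ending in the C8-iodo butenolide | CCCC(=O)O[C@@H]1C=C(C)[C@H](C=O)[C@](C)([C@H]1OC(=O)CCC)[C@@H](OC(=O)CC)CC/C(C)=C\[C@@H]2OC(=O)C(C)=C2I
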